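**Retrosynthetic overview**

- Ring C, the butenolide (C13, C14, C15, O, C16), is cut at O–C15: it is the cycloisomer of a 2-alkylbuta-2,3-dienoate. Its carbons C13–C16 are those of but-2-ynoic acid, and the cumulated C13=C14=C15 unit holds C15 within reach of the carbonyl oxygen on C16, so one flask can join a C12 iodide to tert-butyl but-2-ynoate (C12–C13) and close ring C (O–C15).
- The decalin comes from one oxidative radical bicyclization of an acyclic α-methyl β-keto ester (trivalent manganese, divalent copper): C4–C5 closes ring A, C9–C10 closes ring B, and loss of a C17 hydrogen gives the C8=C17 alkene. The C3 ketone is a temporary activating group (removed by Barton–McCombie deoxygenation); C20 travels as a diethyl acetal, so that a free C20 carbinol never faces the C19 ester (19,20-lactone).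
- The acyclic chain is built by Negishi carboalumination/oxirane opening (C8=C9), addition of lithiated 2-bromoacrolein acetal (C10, C20, C1), Johnson–Claisen rearrangement (C5=C10, C2, C3) and acylation of methyl propanoate enolate (C4, C18, C19).
- Absolute configuration: enzymatic kinetic resolution of the racemic bicyclic C3 ketone 19, the first chiral ring compound. Ring order: A, B, then C.

Key step: step 14

Remark: labdane numbering is used for all bicyclic compounds (C1–C10 decalin, C11–C16 side chain, C17 on C8, C18 and C19 on C4, C20 on C10; the C4 descriptor reads R in 3-oxygenated intermediates only because of priority). 2-Bromo-3,3-diethoxyprop-1-ene is taken as a commercial reagent. The bicyclization product 19 is a racemate; it is named and drawn as the enantiomer that is carried forward, and its mirror image is removed in step 10.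

**Step 1**
Reactants: 1 tert-butyl(dimethyl)(pent-4-yn-1-yloxy)silane; 2 oxirane
Product: 5 (3E)-7-{[tert-butyl(dimethyl)silyl]oxy}-4-methylhept-3-en-1-ol, via alkenylalane 3 (not isolated), via lithium alanate 4 (not isolated)
Conditions: Me3Al (2 equiv), Cp2ZrCl2 (0.25 equiv), CH2Cl2, 0 °C to rt; then n-BuLi, hexane/THF, −78 °C; then 2, −78 °C to rt; aq. NH4Cl
Reagents that add atoms: trimethylaluminium, C[Al](C)C
Why: Negishi zirconium-catalysed carboalumination adds methyl and aluminium syn across the terminal alkyne with methyl on the internal carbon, and the derived alkenylalanate opens oxirane with retention, so the trisubstituted C8=C9 alkene is formed as the (E) isomer (no stereocentre is formed).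

**Step 2**
Reactants: 5 (3E)-7-{[tert-butyl(dimethyl)silyl]oxy}-4-methylhept-3-en-1-ol
Product: 6 tert-butyl{[(4E)-7-chloro-4-methylhept-4-en-1-yl]oxy}dimethylsilane
Conditions: PPh3, NCS, CH2Cl2, 0 °C to rt
Reagents that add atoms: N-chlorosuccinimide, O=C1CCC(=O)N1Cl
Why: Appel-type chlorination converts the primary alcohol into the chloride by SN2 displacement at C12 under neutral conditions that leave silyl ether and alkene untouched; the chloride is the masked leaving group for the butenolide annulation.

**Step 3**
Reactants: 6 tert-butyl{[(4E)-7-chloro-4-methylhept-4-en-1-yl]oxy}dimethylsilane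
Product: 7 (4E)-7-chloro-4-methylhept-4-en-1-ol
Conditions: PPTS (cat.), MeOH, 40 °C
Reagents that add atoms: none
Why: Acid-catalysed methanolysis of the primary silyl ether (desilylation) should free the C5 alcohol without touching the primary chloride or the trisubstituted alkene.

**Step 4**
Reactants: 7 (4E)-7-chloro-4-methylhept-4-en-1-ol
Product: 8 (4E)-7-chloro-4-methylhept-4-enal
Conditions: Dess–Martin periodinane, CH2Cl2, rt
Reagents that add atoms: none
Why: Dess–Martin oxidation should give the aldehyde under neutral conditions without migration of the γ,δ-alkene.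

**Step 5**
Reactants: 8 (4E)-7-chloro-4-methylhept-4-enal; 9 2-bromo-3,3-diethoxyprop-1-ene
Product: 11 (6E)-9-chloro-2-(diethoxymethyl)-6-methylnona-1,6-dien-3-ol (racemic carbinol), via vinyllithium 10 (not isolated)
Conditions: 9, t-BuLi (2 equiv), Et2O, −78 °C; then 8, −78 °C; aq. NH4Cl
Reagents that add atoms: none
Why: Bromine–lithium exchange and 1,2-addition of the 2-lithioacrolein acetal to the aldehyde should give the 2-substituted allylic alcohol; the new carbinol centre is racemic and is consumed in step 6, and the primary chloride is inert at −78 °C.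

**Step 6**
Reactants: 11 (6E)-9-chloro-2-(diethoxymethyl)-6-methylnona-1,6-dien-3-ol; 12 1,1,1-triethoxyethane
Product: 14 ethyl (4Z,8E)-11-chloro-4-(diethoxymethyl)-8-methylundeca-4,8-dienoate, via ketene acetal 13 (not isolated)
Conditions: 12 (6 equiv), EtCO2H (cat.), 135 °C, EtOH distilled off
Reagents that add atoms: none
Why: Johnson–Claisen rearrangement through a chair transition state with the C6 chain equatorial should place C6 cis to the acetal carbon C20 and trans to C1 in the new C5=C10 alkene (the geometry needed for trans ring fusion) while adding C2 and C3.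

**Step 7**
Reactants: 14 ethyl (4Z,8E)-11-chloro-4-(diethoxymethyl)-8-methylundeca-4,8-dienoate
Product: 15 (4Z,8E)-11-chloro-4-(diethoxymethyl)-N-methoxy-N,8-dimethylundeca-4,8-dienamide
Conditions: MeNH(OMe)·HCl, i-PrMgCl, THF, −20 to 0 °C
Reagents that add atoms: N,O-dimethylhydroxylamine hydrochloride, CNOC.Cl
Why: Aminolysis of the ester by the magnesium amide of N,O-dimethylhydroxylamine should give the Weinreb amide, an acyl donor that accepts one carbon nucleophile only.

**Step 8**
Reactants: 15 (4Z,8E)-11-chloro-4-(diethoxymethyl)-N-methoxy-N,8-dimethylundeca-4,8-dienamide; 16 methyl propanoate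
Product: 18 methyl (6Z,10E)-13-chloro-6-(diethoxymethyl)-2,10-dimethyl-3-oxotrideca-6,10-dienoate (C2 epimers), via lithium enolate 17 (not isolated)
Conditions: 16, LiN(i-Pr)2, THF, −78 °C; then 15, −78 to 0 °C; aq. NH4Cl, 0 °C
Reagents that add atoms: none
Why: Weinreb ketone synthesis with an ester enolate (crossed Claisen-type acylation) should give, through a stable chelated adduct, the α-methyl β-keto ester that carries C4, C18 and C19; C4 is epimerisable here and is fixed in step 9.

**Step 9**
Reactants: 18 methyl (6Z,10E)-13-chloro-6-(diethoxymethyl)-2,10-dimethyl-3-oxotrideca-6,10-dienoate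
Product: 19 methyl (4R,5R,9S,10S)-12-chloro-20,20-diethoxy-3-oxo-13,14,15,16-tetranorlabd-8(17)-en-19-oate (racemate)
Conditions: Mn(OAc)3·2H2O (2.2 equiv), Cu(OAc)2·H2O (0.2 equiv), degassed EtOH, rt
Reagents that add atoms: none
Why: Oxidative free-radical polyene bicyclization: trivalent manganese turns the keto ester enol into the C4 radical, which closes ring A 6-endo onto C5 and then ring B 6-endo onto C9 through a chair–chair arrangement of the two geometrically defined trisubstituted alkenes (anti addition across C5=C10, so H-5 is trans to C20; C11 equatorial; the C4 ester axial and syn to C20, as is usual for α-methyl β-keto ester radicals), and divalent copper oxidizes the tertiary C8 radical with loss of a C17 hydrogen to the exocyclic alkene, so all four stereocentres are set relative to one another and the product forms as the racemate.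

**Step 10**
Reactants: 19 methyl (4R,5R,9S,10S)-12-chloro-20,20-diethoxy-3-oxo-13,14,15,16-tetranorlabd-8(17)-en-19-oate (racemate)
Product: 20 methyl (3S,4R,5R,9S,10S)-12-chloro-20,20-diethoxy-3-hydroxy-13,14,15,16-tetranorlabd-8(17)-en-19-oate
Conditions: ketoreductase (selected from a commercial screening panel), NADP+ (cat.), i-PrOH, phosphate buffer pH 7, DMSO (10% v/v), 30 °C, stopped near half conversion; chromatography
Reagents that add atoms: none
Why: Enzymatic ketone reduction run as a kinetic resolution: an enzyme of the kind that accepts 2-methyl-2-alkoxycarbonylcyclohexanones should deliver hydride to the C3 carbonyl of the (4R,5R,9S,10S) enantiomer only (C3 set S, 3β-OH), while the mirror-image ketone stays unreduced and is removed by chromatography, which fixes the absolute configuration at C4, C5, C9 and C10.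

**Step 11**
Reactants: 20 methyl (3S,4R,5R,9S,10S)-12-chloro-20,20-diethoxy-3-hydroxy-13,14,15,16-tetranorlabd-8(17)-en-19-oate
Product: 21 methyl (3S,4R,5R,9S,10S)-12-chloro-20,20-diethoxy-3-[(phenoxycarbonothioyl)oxy]-13,14,15,16-tetranorlabd-8(17)-en-19-oate
Conditions: PhOC(S)Cl, pyridine, DMAP (cat.), CH2Cl2, rt
Reagents that add atoms: O-phenyl carbonochloridothioate, S=C(Cl)Oc1ccccc1
Why: Thioacylation of the hindered secondary alcohol to the phenyl thionocarbonate uses only amine bases, which should avoid retro-aldol opening of the β-hydroxy ester; C3 keeps its configuration.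

**Step 12**
Reactants: 21 methyl (3S,4R,5R,9S,10S)-12-chloro-20,20-diethoxy-3-[(phenoxycarbonothioyl)oxy]-13,14,15,16-tetranorlabd-8(17)-en-19-oate
Product: 22 methyl (4S,5R,9S,10S)-12-chloro-20,20-diethoxy-13,14,15,16-tetranorlabd-8(17)-en-19-oate
Conditions: n-Bu3SnH, AIBN (cat.), toluene, 100 °C
Reagents that add atoms: none
Why: Barton–McCombie deoxygenation: the stannyl radical adds to the thiocarbonyl group, the C3–O bond fragments and the secondary C3 radical takes hydrogen from the tin hydride, which removes the activating oxygen; the primary chloride and the exocyclic alkene should react far more slowly and no stereocentre is touched.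

**Step 13**
Reactants: 22 methyl (4S,5R,9S,10S)-12-chloro-20,20-diethoxy-13,14,15,16-tetranorlabd-8(17)-en-19-oate
Product: 23 methyl (4S,5R,9S,10S)-20,20-diethoxy-12-iodo-13,14,15,16-tetranorlabd-8(17)-en-19-oate
Conditions: NaI, NaHCO3, acetone, reflux
Reagents that add atoms: sodium iodide, [Na+].[I-]
Why: Finkelstein reaction exchanges the primary chloride for the iodide needed in step 14, driven by precipitation of NaCl, with the buffer protecting the acetal.

**Step 14**
Reactants: 23 methyl (4S,5R,9S,10S)-20,20-diethoxy-12-iodo-13,14,15,16-tetranorlabd-8(17)-en-19-oate; 24 tert-butyl but-2-ynoate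
Product: 27 methyl (4S,5R,9S,10S)-20,20-diethoxylabda-8(17),13-dien-16,15-olid-19-oate, via lithium cumulenolate 25 (not isolated), via tert-butyl allenoate 26 (not isolated)
Conditions: 24, LiN(i-Pr)2, THF/HMPA, −78 °C; then 23, −78 to −20 °C; pH 7 buffer, extraction, solvent exchange to CH2Cl2 (26 not purified); then Ph3PAuCl (5 mol%), AgOTf (5 mol%), CH2Cl2, rt
Reagents that add atoms: none
Why: The ynoate 24 is deprotonated at its γ-methyl group to the lithium cumulenolate 25, which the primary iodide alkylates at the α-carbon (SN2), so C12–C13 is formed and the cumulated C13=C14=C15 unit of allenoate 26 appears; cationic monovalent gold then coordinates the terminal C14=C15 π bond, the ester carbonyl oxygen on C16 attacks C15 anti to the metal, the oxonium ion loses its tert-butyl group as 2-methylpropene and the vinylgold species at C14 is protodeaurated to the butenolide. The closest known reaction types are the α-alkylation of lithium allenolates made from 2-alkynoates and the gold- or silver-catalysed cycloisomerization of buta-2,3-dienoates and buta-2,3-dienoic acids to butenolides. Ring C closes in the 5-endo mode with respect to the C14=C15 bond, which is geometrically easy here because this π bond is orthogonal to the conjugated C13=C14 bond and lies in the plane of the ester group, where the lone pair of the carbonyl oxygen points. No stereocentre is formed; the four existing ones are remote from base and catalyst, and the C19 ester is a neopentyl ester without α-hydrogen that should survive the allenolate. The step needs α- rather than γ-alkylation, which the lithium counter-ion, HMPA and the unhindered primary iodide should favour, and O–C15 closure rather than attack at C13 or C14, which ring size (five against three or four atoms) and the terminal position of the gold-activated bond secure. The tert-butyl group is the temporary activating group: it blocks acyl attack during the alkylation and then leaves as the proton source for protodeauration.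

**Step 15**
Reactants: 27 methyl (4S,5R,9S,10S)-20,20-diethoxylabda-8(17),13-dien-16,15-olid-19-oate
Product: 28 methyl (4S,5R,9S,10S)-20-oxolabda-8(17),13-dien-16,15-olid-19-oate (target, CNP0175906.1)
Conditions: aq. HCl (1 M), THF, 0 °C to rt
Reagents that add atoms: water, O
Why: Acid-catalysed acetal hydrolysis should liberate the neopentyl C20 aldehyde, which has no α-hydrogen and cannot epimerise, while butenolide, methyl ester and the exocyclic alkene tolerate dilute aqueous acid at room temperature.

**Compound list**

1 | tert-butyl(dimethyl)(pent-4-yn-1-yloxy)silane | C#CCCCO[Si](C)(C)C(C)(C)C | starting material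
2 | oxirane | C1CO1 | starting material
3 | [(1E)-5-{[tert-butyl(dimethyl)silyl]oxy}-2-methylpent-1-en-1-yl]dimethylalumane | CC(C)(C)[Si](C)(C)OCCC/C(C)=C/[Al](C)C | intermediate
4 | lithium butyl[(1E)-5-{[tert-butyl(dimethyl)silyl]oxy}-2-methylpent-1-en-1-yl]dimethylaluminate | CC(C)(C)[Si](C)(C)OCCC/C(C)=C/[Al-](C)(C)CCCC.[Li+] | intermediate
5 | (3E)-7-{[tert-butyl(dimethyl)silyl]oxy}-4-methylhept-3-en-1-ol | CC(C)(C)[Si](C)(C)OCCC/C(C)=C/CCO | intermediate
6 | tert-butyl{[(4E)-7-chloro-4-methylhept-4-en-1-yl]oxy}dimethylsilane | CC(C)(C)[Si](C)(C)OCCC/C(C)=C/CCCl | intermediate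
7 | (4E)-7-chloro-4-methylhept-4-en-1-ol | OCCC/C(C)=C/CCCl | intermediate
8 | (4E)-7-chloro-4-methylhept-4-enal | O=CCC/C(C)=C/CCCl | intermediate
9 | 2-bromo-3,3-diethoxyprop-1-ene | C=C(Br)C(OCC)OCC | starting material
10 | (3,3-diethoxyprop-1-en-2-yl)lithium | [Li]C(=C)C(OCC)OCC | intermediate
11 | (6E)-9-chloro-2-(diethoxymethyl)-6-methylnona-1,6-dien-3-ol (racemic at C3) | C=C(C(OCC)OCC)C(O)CC/C(C)=C/CCCl | intermediate
12 | 1,1,1-triethoxyethane (triethyl orthoacetate) | CC(OCC)(OCC)OCC | starting material
13 | (6E)-9-chloro-2-(diethoxymethyl)-3-[(1-ethoxyethenyl)oxy]-6-methylnona-1,6-diene | C=C(OCC)OC(CC/C(C)=C/CCCl)C(=C)C(OCC)OCC | intermediate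
14 | ethyl (4Z,8E)-11-chloro-4-(diethoxymethyl)-8-methylundeca-4,8-dienoate | CCOC(=O)CC/C(C(OCC)OCC)=C/CC/C(C)=C/CCCl | intermediate
15 | (4Z,8E)-11-chloro-4-(diethoxymethyl)-N-methoxy-N,8-dimethylundeca-4,8-dienamide | CON(C)C(=O)CC/C(C(OCC)OCC)=C/CC/C(C)=C/CCCl | intermediate
16 | methyl propanoate | CCC(=O)OC | starting material
17 | lithium 1-methoxyprop-1-en-1-olate | CC=C(OC)O[Li] | intermediate
18 | methyl (6Z,10E)-13-chloro-6-(diethoxymethyl)-2,10-dimethyl-3-oxotrideca-6,10-dienoate (C2 epimers) | COC(=O)C(C)C(=O)CC/C(C(OCC)OCC)=C/CC/C(C)=C/CCCl | intermediate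
19 | methyl (4R,5R,9S,10S)-12-chloro-20,20-diethoxy-3-oxo-13,14,15,16-tetranorlabd-8(17)-en-19-oate (racemate, drawn as the enantiomer carried forward; trans-decalin; CO2Me and C20 both β-axial, H-5 and H-9 α) | C=C1CC[C@@H]2[C@](C(OCC)OCC)(CCC(=O)[C@]2(C)C(=O)OC)[C@H]1CCCl | intermediate
20 | methyl (3S,4R,5R,9S,10S)-12-chloro-20,20-diethoxy-3-hydroxy-13,14,15,16-tetranorlabd-8(17)-en-19-oate (3β-OH) | C=C1CC[C@@H]2[C@](C(OCC)OCC)(CC[C@H](O)[C@]2(C)C(=O)OC)[C@H]1CCCl | intermediate
21 | methyl (3S,4R,5R,9S,10S)-12-chloro-20,20-diethoxy-3-[(phenoxycarbonothioyl)oxy]-13,14,15,16-tetranorlabd-8(17)-en-19-oate | C=C1CC[C@@H]2[C@](C(OCC)OCC)(CC[C@H](OC(=S)Oc3ccccc3)[C@]2(C)C(=O)OC)[C@H]1CCCl | intermediate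
22 | methyl (4S,5R,9S,10S)-12-chloro-20,20-diethoxy-13,14,15,16-tetranorlabd-8(17)-en-19-oate | C=C1CC[C@@H]2[C@](C(OCC)OCC)(CCC[C@]2(C)C(=O)OC)[C@H]1CCCl | intermediate
23 | methyl (4S,5R,9S,10S)-20,20-diethoxy-12-iodo-13,14,15,16-tetranorlabd-8(17)-en-19-oate | C=C1CC[C@@H]2[C@](C(OCC)OCC)(CCC[C@]2(C)C(=O)OC)[C@H]1CCI | intermediate
24 | tert-butyl but-2-ynoate | CC#CC(=O)OC(C)(C)C | starting material
25 | lithium 1-tert-butoxybuta-1,2,3-trien-1-olate | C=C=C=C(O[Li])OC(C)(C)C | intermediate
26 | 16-tert-butyl 19-methyl (4S,5R,9S,10S)-20,20-diethoxylabda-8(17),13,14-triene-16,19-dioate | C=C1CC[C@@H]2[C@](C(OCC)OCC)(CCC[C@]2(C)C(=O)OC)[C@H]1CCC(=C=C)C(=O)OC(C)(C)C | intermediate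
27 | methyl (4S,5R,9S,10S)-20,20-diethoxylabda-8(17),13-dien-16,15-olid-19-oate | C=C1CC[C@@H]2[C@](C(OCC)OCC)(CCC[C@]2(C)C(=O)OC)[C@H]1CCC1=CCOC1=O | intermediate
28 | methyl (4S,5R,9S,10S)-20-oxolabda-8(17),13-dien-16,15-olid-19-oate (CNP0175906.1) | C=C1CC[C@@H]2[C@](C=O)(CCC[C@]2(C)C(=O)OC)[C@H]1CCC1=CCOC1=O | target

**Step count and risks**

Total step count: 15. Longest linear sequence: 15 steps (the route is fully linear, 1 to 28).

The three steps most likely to fail:

Step 9 (oxidative bicyclization). The tertiary C10 radical may be oxidized by copper before ring B closes, hydrogen loss at C8 may give endocyclic alkenes besides the C8=C17 isomer, and the allylic acetal may suffer solvolysis in the oxidizing medium.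

Step 14 (key step). The lithium allenolate may alkylate at the γ-carbon or react so slowly with the iodide that self-condensation of the ynoate takes over, and the gold step may stall before protodeauration. The fallback builds the same allenoate by a Wittig reaction with ketene. It sets out from 23: heating with tert-butyl (triphenyl-λ5-phosphanylidene)acetate (MeCN, 80 °C) should C-alkylate the stabilized ylide to the phosphonium iodide F1. Et3N (2.2 equiv) and acetyl chloride (CH2Cl2, 0 °C) should regenerate the ylide and generate ketene, and their Wittig reaction should give the allenoate, so the fallback comes back to the route at 26, which is closed with Ph3PAuCl and AgOTf as in step 14 to give 27.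

Step 10 (enzymatic kinetic resolution). No enzyme of the panel may accept the hindered ketone, or both enantiomers may be reduced at similar rates. The fallback is a classical resolution through diastereomeric esters. It sets out from 19 (racemate): NaBH4 (MeOH, 0 °C) should attack the carbonyl from the face opposite to the axial groups on C4 and C10 and give 20 together with its enantiomer F2. Esterification with (2S)-methoxy(phenyl)acetic acid (DCC, DMAP, CH2Cl2) should give the ester of 20, F3, and the diastereomeric ester of the enantiomer, F4, which are separated by chromatography. K2CO3 in MeOH should cleave F3, and the fallback comes back to the route at 20.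

**Further compounds**

F1 | step 14 | {1-tert-butoxy-1-oxo-4-[(4S,5R,9S,10S)-20,20-diethoxy-19-methoxy-19-oxo-11,12,13,14,15,16-hexanorlabd-8(17)-en-9-yl]butan-2-yl}triphenylphosphonium iodide (C13 epimers) | C=C1CC[C@@H]2[C@](C(OCC)OCC)(CCC[C@]2(C)C(=O)OC)[C@H]1CCC(C(=O)OC(C)(C)C)[P+](c1ccccc1)(c1ccccc1)c1ccccc1.[I-]
F2 | step 10 | methyl (3R,4S,5S,9R,10R)-12-chloro-20,20-diethoxy-3-hydroxy-13,14,15,16-tetranorlabd-8(17)-en-19-oate (enantiomer of 20) | C=C1CC[C@H]2[C@@](C(OCC)OCC)(CC[C@@H](O)[C@@]2(C)C(=O)OC)[C@@H]1CCCl
F3 | step 10 | (2S)-methoxy(phenyl)acetate ester of 20 at O-3 | C=C1CC[C@@H]2[C@](C(OCC)OCC)(CC[C@H](OC(=O)[C@@H](OC)c3ccccc3)[C@]2(C)C(=O)OC)[C@H]1CCCl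
F4 | step 10 | (2S)-methoxy(phenyl)acetate ester of F2 at O-3 | C=C1CC[C@H]2[C@@](C(OCC)OCC)(CC[C@@H](OC(=O)[C@@H](OC)c3ccccc3)[C@@]2(C)C(=O)OC)[C@@H]1CCCl
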